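**Retrosynthetic overview**
1. The target comes from its 15-O-TBDPS ether; the ten-membered carbocycle is closed last, by ring-closing metathesis at C2=C3.
2. The C8 ester is installed by Mitsunobu inversion with (2Z)-4-acetoxy-2-methylbut-2-enoic acid (fragment C, from but-2-yn-1-ol).
3. Key C7–C8 bond: intermolecular zinc Barbier allylation of a β,γ-epoxy aldehyde (fragment A) by a 3-(bromomethyl)butenolide (fragment B); this creates the α-methylene-γ-butyrolactone and sets C7 and C8 from C6.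
4. Fragment A: but-3-yn-1-ol, carboalumination, Sharpless epoxidation (C1, C10). Fragment B: propargyl alcohol plus acrolein, Sharpless kinetic resolution (C6), trans-hydroalumination/iodination, metathesis, Stille vinylation.
5. Ring order: oxirane, then butenolide (converted into the methylene lactone by the Barbier step), then the ten-membered ring.

Assumption and notation: positions use germacrane numbering (C1/C10 epoxide, C2=C3 and C4=C5 diene, C6 lactone O–CH, C7, C8 ester carbon, C11–C13 methylene lactone, C15 hydroxymethyl); TBS = tert-butyldimethylsilyl, TBDPS = tert-butyldiphenylsilyl.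

**Fragment A**

Step 1
Reactants: 1 but-3-yn-1-ol
Product: 2 tert-butyl(but-3-yn-1-yloxy)dimethylsilane
Conditions: TBSCl, imidazole, CH2Cl2, 0 °C to rt
Reagents that add atoms: tert-butyl(chloro)dimethylsilane, CC(C)(C)[Si](C)(C)Cl
Why: Routine silylation protects the future C8 oxygen through the organometallic and Wittig steps.

Step 2
Reactants: 2 tert-butyl(but-3-yn-1-yloxy)dimethylsilane
Product: 5 (2E)-5-(TBS-oxy)-3-methylpent-2-en-1-ol, via alkenyldimethylalane 3 (not isolated), via lithium alkenylalanate 4 (not isolated)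
Conditions: AlMe3 (2 equiv), Cp2ZrCl2 (0.25 equiv), CH2Cl2, 0 °C to rt; then n-BuLi, hexane/THF, −78 °C; (CH2O)n, rt; aqueous work-up
Reagents that add atoms: trimethylaluminium, C[Al](C)C; paraformaldehyde (formaldehyde unit), C=O
Why: Negishi zirconium-catalysed carboalumination adds methyl and aluminium syn with methyl on the internal carbon, and hydroxymethylation of the alanate occurs with retention, so the trisubstituted olefin (future C1/C10) is E.

Step 3
Reactants: 5 (2E)-5-(TBS-oxy)-3-methylpent-2-en-1-ol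
Product: 6 {(2R,3R)-3-[2-(TBS-oxy)ethyl]-3-methyloxiran-2-yl}methanol
Conditions: Ti(OiPr)4 (10 mol%), D-(−)-diethyl tartrate (12 mol%), t-BuOOH (2 equiv), 4 Å MS, CH2Cl2, −20 °C
Reagents that add atoms: tert-butyl hydroperoxide, CC(C)(C)OO
Why: Sharpless asymmetric epoxidation with D-(−)-tartrate gives the (2R,3R)-epoxide (the mirror image of the (2S,3S)-epoxide that geraniol gives with L-(+)-tartrate), which becomes C1 (R) and C10 (R).

Step 4
Reactants: 6 {(2R,3R)-3-[2-(TBS-oxy)ethyl]-3-methyloxiran-2-yl}methanol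
Product: 7 (2S,3R)-3-[2-(TBS-oxy)ethyl]-3-methyloxirane-2-carbaldehyde
Conditions: TEMPO (10 mol%), PhI(OAc)2 (1.1 equiv), CH2Cl2, rt
Reagents that add atoms: none
Why: Nitroxyl-catalysed oxidation stops at the aldehyde and leaves the epoxide and its stereocentres untouched (the descriptor changes only through CIP priorities).

Step 5
Reactants: 7 (2S,3R)-3-[2-(TBS-oxy)ethyl]-3-methyloxirane-2-carbaldehyde
Product: 8 tert-butyl{2-[(2R,3R)-3-ethenyl-2-methyloxiran-2-yl]ethoxy}dimethylsilane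
Conditions: Ph3PCH3Br, KN(SiMe3)2, THF, −78 to 0 °C
Reagents that add atoms: methyltriphenylphosphonium bromide, [Br-].C[P+](c1ccccc1)(c1ccccc1)c1ccccc1
Why: Wittig methylenation of the α,β-epoxy aldehyde gives the vinyl epoxide needed for the final metathesis, done here before any base-sensitive lactone exists.

Step 6
Reactants: 8 tert-butyl{2-[(2R,3R)-3-ethenyl-2-methyloxiran-2-yl]ethoxy}dimethylsilane
Product: 9 2-[(2R,3R)-3-ethenyl-2-methyloxiran-2-yl]ethan-1-ol
Conditions: Bu4NF, THF, 0 °C; concentrate cold (volatile)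
Reagents that add atoms: none
Why: Fluoride desilylation frees the primary alcohol without opening the vinyl epoxide.

Step 7
Reactants: 9 2-[(2R,3R)-3-ethenyl-2-methyloxiran-2-yl]ethan-1-ol
Product: 10 [(2R,3R)-3-ethenyl-2-methyloxiran-2-yl]acetaldehyde
Conditions: Dess–Martin periodinane, NaHCO3, CH2Cl2, 0 °C; filtered, used at once as a cold THF solution
Reagents that add atoms: none
Why: Buffered Dess–Martin oxidation is fast and non-basic, which keeps the β,γ-epoxy aldehyde from eliminating to the γ-hydroxy enal before it is used.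

**Fragment B**

Step 8
Reactants: 11 prop-2-yn-1-ol
Product: 12 tert-butyl(diphenyl)(prop-2-yn-1-yloxy)silane
Conditions: TBDPSCl, imidazole, CH2Cl2, 0 °C to rt
Reagents that add atoms: tert-butyl(chloro)diphenylsilane, CC(C)(C)[Si](Cl)(c1ccccc1)c1ccccc1
Why: The robust silyl ether protects the future C15 oxygen until the last step.

Step 9
Reactants: 12 tert-butyl(diphenyl)(prop-2-yn-1-yloxy)silane; 13 prop-2-enal (acrolein)
Product: 15 rac-6-(TBDPS-oxy)hex-1-en-4-yn-3-ol, via lithium acetylide 14 (not isolated)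
Conditions: n-BuLi, THF, −78 °C; then acrolein, −78 °C; H2O quench
Reagents that add atoms: none
Why: The lithium acetylide adds 1,2 to acrolein at low temperature, giving the vinyl alkynyl carbinol that carries C4–C7 and C15.

Step 10
Reactants: 15 rac-6-(TBDPS-oxy)hex-1-en-4-yn-3-ol
Product: 16 (3S)-6-(TBDPS-oxy)hex-1-en-4-yn-3-ol
Conditions: Ti(OiPr)4 (1.0 equiv), L-(+)-diisopropyl tartrate (1.2 equiv), t-BuOOH (0.6 equiv), 4 Å MS, CH2Cl2, −20 °C, to about 60% conversion
Reagents that add atoms: none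
Why: Sharpless kinetic resolution with L-(+)-tartrate epoxidises the vinyl group of the (R)-carbinol much faster, leaving the (S)-alcohol (future C6) in high ee.

Step 11
Reactants: 16 (3S)-6-(TBDPS-oxy)hex-1-en-4-yn-3-ol
Product: 18 (3S,4Z)-6-(TBDPS-oxy)-5-iodohexa-1,4-dien-3-ol, via sodium alkenylaluminate 17 (not isolated)
Conditions: NaAlH2(OCH2CH2OMe)2 (Red-Al), THF, −20 to 0 °C; EtOAc; then I2, THF, −78 °C
Reagents that add atoms: iodine, II
Why: Hydroxyl-directed trans-hydroalumination places aluminium on the alkyne carbon distal to the alkoxide, and iodinolysis with retention gives the Z-iodoalkene with the carbinol carbon cis to iodine, which fixes the C4=C5 geometry.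

Step 12
Reactants: 19 methyl 2-(hydroxymethyl)prop-2-enoate
Product: 20 methyl 2-[(TBS-oxy)methyl]prop-2-enoate
Conditions: TBSCl, imidazole, CH2Cl2, 0 °C to rt
Reagents that add atoms: tert-butyl(chloro)dimethylsilane, CC(C)(C)[Si](C)(C)Cl
Why: Silylation masks the future C13 oxygen so that the palladium-catalysed step can precede bromide formation.

Step 13
Reactants: 20 methyl 2-[(TBS-oxy)methyl]prop-2-enoate
Product: 21 2-[(TBS-oxy)methyl]prop-2-enoic acid
Conditions: LiOH, THF/H2O, 0 °C to rt; then 1 M HCl to pH 4, 0 °C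
Reagents that add atoms: lithium hydroxide, [Li+].[OH-]
Why: Saponification of the methyl ester gives the acid for the acylation, the primary silyl ether surviving the cold mild acidification.

Step 14
Reactants: 18 (3S,4Z)-6-(TBDPS-oxy)-5-iodohexa-1,4-dien-3-ol; 21 2-[(TBS-oxy)methyl]prop-2-enoic acid
Product: 22 (3S,4Z)-6-(TBDPS-oxy)-5-iodohexa-1,4-dien-3-yl 2-[(TBS-oxy)methyl]prop-2-enoate
Conditions: DCC, DMAP (10 mol%), CH2Cl2, 0 °C to rt
Reagents that add atoms: none
Why: Steglich esterification acylates the secondary alcohol under neutral conditions without ionising the doubly allylic carbinol.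

Step 15
Reactants: 22 (3S,4Z)-6-(TBDPS-oxy)-5-iodohexa-1,4-dien-3-yl 2-[(TBS-oxy)methyl]prop-2-enoate
Product: 23 (5S)-3-[(TBS-oxy)methyl]-5-[(1Z)-3-(TBDPS-oxy)-2-iodoprop-1-en-1-yl]furan-2(5H)-one
Conditions: second-generation Grubbs catalyst RuCl2(=CHPh)(PCy3)(H2IMes) (5 mol%), CH2Cl2, 40 °C
Reagents that add atoms: none
Why: Ring-closing metathesis between the terminal vinyl group and the acrylate forms the butenolide, the trisubstituted iodoalkene being inert to the ruthenium carbene.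

Step 16
Reactants: 23 (5S)-3-[(TBS-oxy)methyl]-5-[(1Z)-3-(TBDPS-oxy)-2-iodoprop-1-en-1-yl]furan-2(5H)-one
Product: 24 (5R)-3-[(TBS-oxy)methyl]-5-{(1E)-2-[(TBDPS-oxy)methyl]buta-1,3-dien-1-yl}furan-2(5H)-one
Conditions: Bu3SnCH=CH2, Pd2(dba)3 (5 mol%), AsPh3 (20 mol%), NMP, rt
Reagents that add atoms: tributyl(ethenyl)stannane, C=C[Sn](CCCC)(CCCC)CCCC
Why: Stille coupling replaces iodide by vinyl with retention under neutral conditions, giving the diene with C6 cis to C3 (the descriptors change only through CIP priorities).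

Step 17
Reactants: 24 (5R)-3-[(TBS-oxy)methyl]-5-{(1E)-2-[(TBDPS-oxy)methyl]buta-1,3-dien-1-yl}furan-2(5H)-one
Product: 25 (5R)-5-{(1E)-2-[(TBDPS-oxy)methyl]buta-1,3-dien-1-yl}-3-(hydroxymethyl)furan-2(5H)-one
Conditions: pyridinium p-toluenesulfonate (20 mol%), MeOH, rt
Reagents that add atoms: none
Why: Mild acidic methanolysis removes the primary TBS ether selectively, the TBDPS ether being about a hundred times more stable to acid.

Step 18
Reactants: 25 (5R)-5-{(1E)-2-[(TBDPS-oxy)methyl]buta-1,3-dien-1-yl}-3-(hydroxymethyl)furan-2(5H)-one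
Product: 26 (5R)-3-(bromomethyl)-5-{(1E)-2-[(TBDPS-oxy)methyl]buta-1,3-dien-1-yl}furan-2(5H)-one
Conditions: CBr4, PPh3, CH2Cl2, 0 °C
Reagents that add atoms: tetrabromomethane, BrC(Br)(Br)Br
Why: The Appel reaction converts the primary allylic alcohol into the bromide without base, which the acidic C6–H of the dienyl butenolide would not tolerate.

**Fragment C**

Step 19
Reactants: 27 but-2-yn-1-ol
Product: 29 (2Z)-3-iodobut-2-en-1-ol, via sodium alkenylaluminate 28 (not isolated)
Conditions: NaAlH2(OCH2CH2OMe)2 (Red-Al), THF, 0 °C; EtOAc; then I2, THF, −78 °C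
Reagents that add atoms: iodine, II
Why: Directed trans-hydroalumination and iodinolysis give only the Z-iodoalkene, which fixes the cis relation of the future carboxyl and acetoxymethyl groups.

Step 20
Reactants: 29 (2Z)-3-iodobut-2-en-1-ol
Product: 30 tert-butyl{[(2Z)-3-iodobut-2-en-1-yl]oxy}dimethylsilane
Conditions: TBSCl, imidazole, CH2Cl2, 0 °C to rt
Reagents that add atoms: tert-butyl(chloro)dimethylsilane, CC(C)(C)[Si](C)(C)Cl
Why: Silyl protection allows halogen–lithium exchange in the next step.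

Step 21
Reactants: 30 tert-butyl{[(2Z)-3-iodobut-2-en-1-yl]oxy}dimethylsilane
Product: 32 tert-butyl (2Z)-4-(TBS-oxy)-2-methylbut-2-enoate, via vinyllithium 31 (not isolated)
Conditions: t-BuLi (2.1 equiv), Et2O, −78 °C; then Boc2O, −78 °C to rt
Reagents that add atoms: di-tert-butyl dicarbonate, CC(C)(C)OC(=O)OC(=O)OC(C)(C)C
Why: Iodine–lithium exchange is stereoretentive at −78 °C and acylation with Boc2O gives the tert-butyl ester, chosen because it can later be cleaved without touching an acetate.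

Step 22
Reactants: 32 tert-butyl (2Z)-4-(TBS-oxy)-2-methylbut-2-enoate
Product: 33 tert-butyl (2Z)-4-hydroxy-2-methylbut-2-enoate
Conditions: Bu4NF, AcOH (1:1), THF, 0 °C
Reagents that add atoms: none
Why: Buffered fluoride removes the silyl group, and the bulky tert-butyl ester suppresses lactonisation of the Z-γ-hydroxy enoate to the butenolide.

Step 23
Reactants: 33 tert-butyl (2Z)-4-hydroxy-2-methylbut-2-enoate
Product: 34 tert-butyl (2Z)-4-(acetyloxy)-2-methylbut-2-enoate
Conditions: Ac2O, pyridine, DMAP (5 mol%), CH2Cl2, 0 °C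
Reagents that add atoms: acetic anhydride, CC(=O)OC(C)=O
Why: Acetylation of the primary allylic alcohol installs the side-chain acetate while the carboxyl group is still masked.

Step 24
Reactants: 34 tert-butyl (2Z)-4-(acetyloxy)-2-methylbut-2-enoate
Product: 35 (2Z)-4-(acetyloxy)-2-methylbut-2-enoic acid
Conditions: CF3CO2H/CH2Cl2 (1:4), 0 °C; toluene co-evaporation
Reagents that add atoms: none
Why: Acidolysis of the tert-butyl ester (loss of isobutene) frees the acid without hydrolysing the acetate or isomerising the Z-olefin.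

**Fragment union and endgame**

Step 25
Reactants: 26 (5R)-3-(bromomethyl)-5-{(1E)-2-[(TBDPS-oxy)methyl]buta-1,3-dien-1-yl}furan-2(5H)-one; 10 [(2R,3R)-3-ethenyl-2-methyloxiran-2-yl]acetaldehyde
Product: 37 (4R,5R)-4-{(1S)-2-[(2R,3R)-3-ethenyl-2-methyloxiran-2-yl]-1-hydroxyethyl}-5-{(1E)-2-[(TBDPS-oxy)methyl]buta-1,3-dien-1-yl}-3-methylideneoxolan-2-one, via allylzinc bromide 36 (not isolated)
Conditions: Zn dust (3 equiv), THF/sat. aq. NH4Cl (2:1), 0 °C, 1 h
Reagents that add atoms: none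
Why: In this Barbier-type carbonyl allylation the allylzinc adds through its γ-carbon (C7) anti to the C6 dienyl group via a chair Zimmerman–Traxler transition state, giving the trans-lactone (C7 R) and the 7,8-anti alcohol (C8 S).

Step 26
Reactants: 37 the Barbier adduct; 35 (2Z)-4-(acetyloxy)-2-methylbut-2-enoic acid
Product: 38 (1R)-2-[(2R,3R)-3-ethenyl-2-methyloxiran-2-yl]-1-[(2R,3R)-2-{(1E)-2-[(TBDPS-oxy)methyl]buta-1,3-dien-1-yl}-4-methylidene-5-oxooxolan-3-yl]ethyl (2Z)-4-(acetyloxy)-2-methylbut-2-enoate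
Conditions: PPh3, diisopropyl azodicarboxylate, THF, 0 °C to rt
Reagents that add atoms: none
Why: Mitsunobu esterification displaces the alkoxyphosphonium by SN2, inverting C8 from S to the required R while attaching the side chain without base that could isomerise the Z-enoate.

Step 27
Reactants: 38 the C8 ester
Product: 39 15-O-TBDPS ether of the target (ten-membered ring closed with C2=C3 Z)
Conditions: second-generation Grubbs catalyst RuCl2(=CHPh)(PCy3)(H2IMes) (10 mol% in two portions), toluene (1 mM), 80 °C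
Reagents that add atoms: none
Why: Ring-closing metathesis joins the vinyl epoxide and the terminal vinyl of the diene, the hindered trisubstituted C4=C5 olefin staying out of the reaction and ring strain enforcing the Z C2=C3 olefin.

Step 28
Reactants: 39 15-O-TBDPS ether of the target
Product: 40 CNP0103272.1, (1R,6R,7R,8R,10R)-8-{[(2Z)-4-(acetyloxy)-2-methylbut-2-enoyl]oxy}-1,10-epoxy-15-hydroxygermacra-2Z,4E,11(13)-trien-12,6-olide
Conditions: Bu4NF, AcOH (1:1), THF, 0 °C to rt
Reagents that add atoms: none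
Why: Acetic acid-buffered fluoride cleaves the silyl ether without harming the acetate, the Z-enoate, the vinyl epoxide or the α-methylene lactone.

**Compound list**

1 | but-3-yn-1-ol | C#CCCO | starting material
2 | tert-butyl(but-3-yn-1-yloxy)dimethylsilane | C#CCCO[Si](C)(C)C(C)(C)C | intermediate
3 | [(1E)-4-(TBS-oxy)-2-methylbut-1-en-1-yl]dimethylalane | C[Al](C)/C=C(\C)CCO[Si](C)(C)C(C)(C)C | intermediate (not isolated)
4 | lithium butyl[(1E)-4-(TBS-oxy)-2-methylbut-1-en-1-yl]dimethylaluminate | [Li+].CCCC[Al-](C)(C)/C=C(\C)CCO[Si](C)(C)C(C)(C)C | intermediate (not isolated)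
5 | (2E)-5-(TBS-oxy)-3-methylpent-2-en-1-ol | OC/C=C(\C)CCO[Si](C)(C)C(C)(C)C | intermediate
6 | {(2R,3R)-3-[2-(TBS-oxy)ethyl]-3-methyloxiran-2-yl}methanol | OC[C@H]1O[C@]1(C)CCO[Si](C)(C)C(C)(C)C | intermediate
7 | (2S,3R)-3-[2-(TBS-oxy)ethyl]-3-methyloxirane-2-carbaldehyde | O=C[C@H]1O[C@]1(C)CCO[Si](C)(C)C(C)(C)C | intermediate
8 | tert-butyl{2-[(2R,3R)-3-ethenyl-2-methyloxiran-2-yl]ethoxy}dimethylsilane | C=C[C@H]1O[C@]1(C)CCO[Si](C)(C)C(C)(C)C | intermediate
9 | 2-[(2R,3R)-3-ethenyl-2-methyloxiran-2-yl]ethan-1-ol | C=C[C@H]1O[C@]1(C)CCO | intermediate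
10 | [(2R,3R)-3-ethenyl-2-methyloxiran-2-yl]acetaldehyde | C=C[C@H]1O[C@]1(C)CC=O | intermediate
11 | prop-2-yn-1-ol | C#CCO | starting material
12 | tert-butyl(diphenyl)(prop-2-yn-1-yloxy)silane | C#CCO[Si](c1ccccc1)(c1ccccc1)C(C)(C)C | intermediate
13 | prop-2-enal (acrolein) | C=CC=O | starting material
14 | lithium 3-(TBDPS-oxy)prop-1-yn-1-ide | [Li]C#CCO[Si](c1ccccc1)(c1ccccc1)C(C)(C)C | intermediate (not isolated)
15 | rac-6-(TBDPS-oxy)hex-1-en-4-yn-3-ol | C=CC(O)C#CCO[Si](c1ccccc1)(c1ccccc1)C(C)(C)C | intermediate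
16 | (3S)-6-(TBDPS-oxy)hex-1-en-4-yn-3-ol | C=C[C@H](O)C#CCO[Si](c1ccccc1)(c1ccccc1)C(C)(C)C | intermediate
17 | sodium (5S)-5-ethenyl-2,2-bis(2-methoxyethoxy)-3-[(TBDPS-oxy)methyl]-2,5-dihydro-1,2-oxaluminol-2-uide (cyclic alkenylaluminate of 16) | [Na+].C=C[C@@H]1O[Al-](OCCOC)(OCCOC)C(CO[Si](c2ccccc2)(c2ccccc2)C(C)(C)C)=C1 | intermediate (not isolated)
18 | (3S,4Z)-6-(TBDPS-oxy)-5-iodohexa-1,4-dien-3-ol | C=C[C@H](O)/C=C(\I)CO[Si](c1ccccc1)(c1ccccc1)C(C)(C)C | intermediate
19 | methyl 2-(hydroxymethyl)prop-2-enoate | C=C(CO)C(=O)OC | starting material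
20 | methyl 2-[(TBS-oxy)methyl]prop-2-enoate | C=C(CO[Si](C)(C)C(C)(C)C)C(=O)OC | intermediate
21 | 2-[(TBS-oxy)methyl]prop-2-enoic acid | C=C(CO[Si](C)(C)C(C)(C)C)C(=O)O | intermediate
22 | (3S,4Z)-6-(TBDPS-oxy)-5-iodohexa-1,4-dien-3-yl 2-[(TBS-oxy)methyl]prop-2-enoate | C=C[C@H](OC(=O)C(=C)CO[Si](C)(C)C(C)(C)C)/C=C(\I)CO[Si](c1ccccc1)(c1ccccc1)C(C)(C)C | intermediate
23 | (5S)-3-[(TBS-oxy)methyl]-5-[(1Z)-3-(TBDPS-oxy)-2-iodoprop-1-en-1-yl]furan-2(5H)-one | O=C1O[C@H](/C=C(\I)CO[Si](c2ccccc2)(c2ccccc2)C(C)(C)C)C=C1CO[Si](C)(C)C(C)(C)C | intermediate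
24 | (5R)-3-[(TBS-oxy)methyl]-5-{(1E)-2-[(TBDPS-oxy)methyl]buta-1,3-dien-1-yl}furan-2(5H)-one | O=C1O[C@H](/C=C(\C=C)CO[Si](c2ccccc2)(c2ccccc2)C(C)(C)C)C=C1CO[Si](C)(C)C(C)(C)C | intermediate
25 | (5R)-5-{(1E)-2-[(TBDPS-oxy)methyl]buta-1,3-dien-1-yl}-3-(hydroxymethyl)furan-2(5H)-one | O=C1O[C@H](/C=C(\C=C)CO[Si](c2ccccc2)(c2ccccc2)C(C)(C)C)C=C1CO | intermediate
26 | (5R)-3-(bromomethyl)-5-{(1E)-2-[(TBDPS-oxy)methyl]buta-1,3-dien-1-yl}furan-2(5H)-one | O=C1O[C@H](/C=C(\C=C)CO[Si](c2ccccc2)(c2ccccc2)C(C)(C)C)C=C1CBr | intermediate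
27 | but-2-yn-1-ol | CC#CCO | starting material
28 | sodium 2,2-bis(2-methoxyethoxy)-3-methyl-2,5-dihydro-1,2-oxaluminol-2-uide (cyclic alkenylaluminate of 27) | [Na+].CC1=CCO[Al-]1(OCCOC)OCCOC | intermediate (not isolated)
29 | (2Z)-3-iodobut-2-en-1-ol | C/C(I)=C/CO | intermediate
30 | tert-butyl{[(2Z)-3-iodobut-2-en-1-yl]oxy}dimethylsilane | C/C(I)=C/CO[Si](C)(C)C(C)(C)C | intermediate
31 | [(2E)-4-(TBS-oxy)but-2-en-2-yl]lithium | C/C([Li])=C/CO[Si](C)(C)C(C)(C)C | intermediate (not isolated)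
32 | tert-butyl (2Z)-4-(TBS-oxy)-2-methylbut-2-enoate | C/C(C(=O)OC(C)(C)C)=C/CO[Si](C)(C)C(C)(C)C | intermediate
33 | tert-butyl (2Z)-4-hydroxy-2-methylbut-2-enoate | C/C(C(=O)OC(C)(C)C)=C/CO | intermediate
34 | tert-butyl (2Z)-4-(acetyloxy)-2-methylbut-2-enoate | C/C(C(=O)OC(C)(C)C)=C/COC(C)=O | intermediate
35 | (2Z)-4-(acetyloxy)-2-methylbut-2-enoic acid | C/C(C(=O)O)=C/COC(C)=O | intermediate
36 | {[(5R)-5-{(1E)-2-[(TBDPS-oxy)methyl]buta-1,3-dien-1-yl}-2-oxo-2,5-dihydrofuran-3-yl]methyl}zinc bromide | O=C1O[C@H](/C=C(\C=C)CO[Si](c2ccccc2)(c2ccccc2)C(C)(C)C)C=C1C[Zn]Br | intermediate (not isolated)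
37 | (4R,5R)-4-{(1S)-2-[(2R,3R)-3-ethenyl-2-methyloxiran-2-yl]-1-hydroxyethyl}-5-{(1E)-2-[(TBDPS-oxy)methyl]buta-1,3-dien-1-yl}-3-methylideneoxolan-2-one | C=C1C(=O)O[C@H](/C=C(\C=C)CO[Si](c2ccccc2)(c2ccccc2)C(C)(C)C)[C@H]1[C@@H](O)C[C@@]1(C)O[C@@H]1C=C | intermediate
38 | (1R)-2-[(2R,3R)-3-ethenyl-2-methyloxiran-2-yl]-1-[(2R,3R)-2-{(1E)-2-[(TBDPS-oxy)methyl]buta-1,3-dien-1-yl}-4-methylidene-5-oxooxolan-3-yl]ethyl (2Z)-4-(acetyloxy)-2-methylbut-2-enoate | C=C1C(=O)O[C@H](/C=C(\C=C)CO[Si](c2ccccc2)(c2ccccc2)C(C)(C)C)[C@H]1[C@H](OC(=O)/C(C)=C\COC(C)=O)C[C@@]1(C)O[C@@H]1C=C | intermediate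
39 | 15-O-TBDPS ether of the target, (1R,6R,7R,8R,10R) | C=C1C(=O)O[C@@H]2/C=C(CO[Si](c3ccccc3)(c3ccccc3)C(C)(C)C)\C=C/[C@H]3O[C@]3(C)C[C@@H](OC(=O)/C(C)=C\COC(C)=O)[C@@H]12 | intermediate
40 | CNP0103272.1, (1R,6R,7R,8R,10R)-8-{[(2Z)-4-(acetyloxy)-2-methylbut-2-enoyl]oxy}-1,10-epoxy-15-hydroxygermacra-2Z,4E,11(13)-trien-12,6-olide | C=C1C(=O)O[C@@H]2/C=C(CO)\C=C/[C@H]3O[C@]3(C)C[C@@H](OC(=O)/C(C)=C\COC(C)=O)[C@@H]12 | target

**Totals and risks**

Total step count: 28. Longest linear sequence: 13 steps (prop-2-yn-1-ol 11 through steps 8–11, 14–18 and 25–28 to 40).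

Most likely to fail, step 27 (closure of the strained ten-membered ring; oligomerisation or no turnover). Fallback: set out from alcohol 37 and change the order of events, so that the metathesis runs on the free, less encumbered (8S)-alcohol. Ring closure of 37 with the same ruthenium carbene gives the macrocyclic (8S)-alcohol 15-O-TBDPS ether F1. A Mitsunobu esterification of F1 with acid 35 (PPh3, diisopropyl azodicarboxylate) then inverts C8 on the ring and returns to the route at 39, bypassing 38.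

Second, step 26 (Mitsunobu on a hindered secondary alcohol; elimination toward C7=C8 or low conversion). Fallback: set out from 37 and replace the redox condensation by a sulfonate displacement. ClCH2SO2Cl and pyridine in CH2Cl2 at 0 °C give the (8S)-chloromethanesulfonate F2. Acid 35 and Cs2CO3 give caesium (2Z)-4-(acetyloxy)-2-methylbut-2-enoate F3, which displaces the sulfonate with inversion (18-crown-6, toluene, rt to 40 °C) and returns to the route at 38.

Third, step 25 (the β,γ-epoxy aldehyde 10 is labile, and chelation of zinc by the epoxide oxygen could erode or reverse the C8 selectivity). Fallback: set out from 26 and 10 and make the union stereoconvergent at C8 instead of relying on one epimer. Any (8R)-epimer of the Barbier adduct F4 is separated and acylated with retention. Acid 35, 2,4,6-trichlorobenzoyl chloride and Et3N give the mixed anhydride F5, which is heated with F4 in toluene at 70 °C without a nucleophilic catalyst (to keep the Z-enoate) and returns to the route at 38. The (8S)-epimer 37 continues through step 26 as before.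

Further compounds
F1 | step 27 | macrocyclic (1R,6R,7R,8S,10R)-8-hydroxy 15-O-TBDPS ether (39 with a free, epimeric C8 hydroxyl in place of the ester) | C=C1C(=O)O[C@@H]2/C=C(CO[Si](c3ccccc3)(c3ccccc3)C(C)(C)C)\C=C/[C@H]3O[C@]3(C)C[C@H](O)[C@@H]12
F2 | step 26 | (1S)-chloromethanesulfonate of 37 | C=C1C(=O)O[C@H](/C=C(\C=C)CO[Si](c2ccccc2)(c2ccccc2)C(C)(C)C)[C@H]1[C@@H](OS(=O)(=O)CCl)C[C@@]1(C)O[C@@H]1C=C
F3 | step 26 | caesium (2Z)-4-(acetyloxy)-2-methylbut-2-enoate | [Cs+].C/C(C(=O)[O-])=C/COC(C)=O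
F4 | step 25 | (1R)-epimer of 37, (4R,5R)-4-{(1R)-2-[(2R,3R)-3-ethenyl-2-methyloxiran-2-yl]-1-hydroxyethyl}-5-{(1E)-2-[(TBDPS-oxy)methyl]buta-1,3-dien-1-yl}-3-methylideneoxolan-2-one | C=C1C(=O)O[C@H](/C=C(\C=C)CO[Si](c2ccccc2)(c2ccccc2)C(C)(C)C)[C@H]1[C@H](O)C[C@@]1(C)O[C@@H]1C=C
F5 | step 25 | (2Z)-4-(acetyloxy)-2-methylbut-2-enoic 2,4,6-trichlorobenzoic anhydride | CC(=O)OC/C=C(/C)C(=O)OC(=O)c1c(Cl)cc(Cl)cc1Cl
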